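## Structural features

The target is a meroterpenoid. An albicane (drim-8(12)-ene) unit, with trans-fused rings A and B, the C4 gem-dimethyl group, the C5–H/C10–CH3 fusion pair, the exocyclic C8=C12 alkene and C9 carrying the C11 methylene, is joined through C11 to C1' of a cyclohexenone. This quinol ring is numbered C1'–C6': C1'–C2' epoxide, C3' carbinol, C4'=C5' alkene with a CH2O group on C4', C6' ketone. The C4' CH2O group is esterified by one carboxyl of 3-hydroxy-3-methylglutaric acid (C1''–C5''); the other carboxyl is free.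

There are three contiguous stereocentres in the decalin (C5, quaternary C10, C9) and three in the quinol ring (quaternary C1', C2', C3'; 1'S,2'S,3'R, epoxide oxygen and C3' hydroxyl trans). The carbinol C3'' (R) is isolated and is stereogenic only because its two carboxymethyl arms differ. The C11 methylene insulates the two triads from each other and C3'' is remote from both, so each set needs its own control element.

Fragile groups are the α,β-epoxy enone with its free carbinol (base, nucleophiles), the exocyclic alkene (acid), the allylic primary ester and the β-hydroxy acid. The real difficulties are: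
- quaternary C10 between C4 (1,3-diaxial methyl groups) and C9;
- the oxidation pattern of the quinol ring (ketone at C6' next to the substituted epoxide carbon, carbinol at C3');
- the trans epoxy alcohol;
- the glutarate centre.

The key step uses ring B as a cyclohexene retron. An oxygen on C8 and the formyl carbon C11 on C9 allow C5–C10 and C8–C9 to be made in one cycloaddition that closes rings A and B together.

## Logic of the disconnections

37 is cut at the O–CH3 bond of 36 and then at the ester C–O bond between the C4' methylene oxygen and C1'', which gives 33 and 35. The acyl unit comes last because a free acid would not pass the earlier steps. 35 carries C3'' in defined form; opening a symmetric anhydride would give both C3'' epimers. The gain is the whole side chain in two steps. The demand is acylation of the primary hydroxyl of 33 beside the C3' hydroxyl and a methyl ester cleavage at neutral pH. 35 goes back to 34 by differentiating two enantiotopic ester groups.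

33 is reached from 31 through 32 by exchanging the C3'–O bond with inversion, and 31 from 30 by cutting the C3'–H bond. A hydride should add to the C3' carbonyl of 30 from the face away from the epoxide oxygen, which gives the cis epoxy alcohol, so the trans relation is set by an SN2 step. The gain is that C3' needs no chiral reagent. The demand is reduction of the C3' carbonyl only and clean substitution at a carbon next to an epoxide.

30 is cut at the C3' carbonyl (ketal in 29), at the two epoxide C–O bonds (28) and at the C3'–OCH3 bond made on dearomatising 27. In 27 only the C6' oxygen is free, so oxidation can give only the C6' ketone with the C3' ketal. In 28 the only unsubstituted β-carbon is C2', so the epoxide must form on C1'=C2'. The gain is the complete quinol ring from a benzene ring in three steps. The demand is face selection by a chiral catalyst, since the decalin is too far away to help.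

27 goes back through 26 (O-allyl bond), 25 (C8=C12 cut to the C8 ketone), 24 and 22 to 14 and 20; the skeletal bond cut is C11–C1', and the C11 oxygen it leaves is removed. Aryllithium addition is the dependable way to join an arene to the neopentyl-type C11. The demand is an arene whose two oxygens are told apart: allyl on the C6' oxygen, methyl on the C3' oxygen. 20 is therefore cut back through 19, 18, 17 and 16 to 15.

14 comes from 13 by saturating C6=C7, and 13 is cut at C5–C10 and C8–C9 to 12. This removes both rings and four stereocentres at once. The demand is an endo, anti transition state and one enal face, at a trisubstituted dienophile.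

12 is traced through 11, 10 and 9 (O–Si bond of the dienol ether; oxidation level at C11) to 8. 8 is cut at C6=C7 to 7, 7 at C3–C4 to 3 and 4, and 3 at C10–C15 and C9–C11 to 1. The C9=C10 geometry is fixed by syn-carbometallation, which avoids the isomer mixtures of a ketone olefination, and no ketal has to be cleaved beside the acid-labile silyl dienol ether. The demand is conjugate rather than 1,2-addition to a β,β-disubstituted enal.

## Other disconnections considered

Alternative 1: The quinol ring is cut at C3'–C4'. Forward, the open-chain (Z)-β-iodoenone epoxy aldehyde A1 would be closed with CrCl2 and catalytic NiCl2 to the 4-methoxybenzyl ether A2.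
- In favour: ketone, carbinol and epoxide positions are fixed by construction; the epoxide configuration can come from a reagent-controlled epoxidation of an allylic alcohol; the conditions are neutral.
- Against: A1 needs a tetrasubstituted epoxide with the bulky C11 group, an aldehyde and a sensitive iodoenone, built in a long linear sequence on the terpenoid. C3' arises in a cyclic transition state that is hard to predict. The cut says nothing about the decalin.
- Comparison: on regiochemistry and epoxide configuration of the quinol ring this alternative is the better one. On C3' the two are equal. On step economy the chosen plan is better (benzene ring to 30 in three steps). Mechanistically both closures are reliable.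

Alternative 2: The two C–O bonds at C3' and C6' are cut. Forward, the dimethoxyarene A3 would be oxidised at a platinum anode in methanolic KOH to the bisketal A4, followed by monohydrolysis.
- In favour: A3 needs no differentiated phenol, which saves about four steps against 20 and step 19; no chemical oxidant is used; the alkene is tolerated.
- Against: the monohydrolysis must choose between the C3'-ketone A5 and the C6'-ketone A6. The cation from the C3' ketal is stabilised by the C1' alkyl group, so A5 should predominate, but only A6 has its free β-carbon on the right double bond for nucleophilic epoxidation.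
- Comparison: the mechanism is of the same kind as step 20. On step economy this alternative is better. On regiocontrol the chosen plan is better, because the free phenol of 27 leaves no choice.

Alternative 3: C4–C5 and C9–C10 are cut. Forward, the (S)-epoxyfarnesyl arene A7 would be treated with Cp2TiCl (trivalent titanium); epoxide opening, two 6-endo radical closures and loss of hydrogen next to the C8 radical give A8.
- In favour: A7 is short to make, one reagent-controlled epoxide sets all decalin centres through a chair–chair transition state, and the C11–arene bond and C8=C12 are there from the start.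
- Against: A8 has a 3β-hydroxyl that must be removed (two steps), bicyclisations of this kind are usually moderate in yield because of monocyclic and alkene-isomeric products, and the arene again has undifferentiated oxygens.
- Comparison: on step economy for the terpenoid half this alternative is clearly better. On stereochemical security it is at least equal. The chosen plan is better in that it carries no extra oxygen and forms the rings by a concerted, geometry-defined step.

Key step: step 8

Assumption: pig liver esterase is taken to hydrolyse 34 to the (S)-half-ester 35. Coupling through its free carboxyl then gives the (R) centre of 37, because the ranking of the two arms is exchanged.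

Abbreviations: TBS = tert-butyldimethylsilyl; TBDPS = tert-butyldiphenylsilyl. Drimane numbering is used for the decalin (12-nordrimane = drimane without C12; natural series, 5α-H, 10β-CH3); C1'–C6' for the six-membered ring.

Step 1
Reactants: 1 5-chloropent-1-yne
Product: 3 (E)-6-chloro-3-methylhex-2-en-1-ol, via alkenylalane 2 (not isolated)
Conditions: Me3Al, Cp2ZrCl2 (20 mol %), CH2Cl2, 0 °C → rt; n-BuLi, THF, −78 °C; (CH2O)n, → rt; aq. HCl
Reagents that add atoms: trimethylaluminium C[Al](C)C; paraformaldehyde (as formaldehyde) C=O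
Why: Zirconium-catalysed syn-carboalumination puts CH3 on the internal and Al on the terminal alkyne carbon; the alanate adds to formaldehyde with retention, so the E allylic alcohol should form; the primary chloride is inert.

Step 2
Reactants: 3 (E)-6-chloro-3-methylhex-2-en-1-ol; 4 3-methylbut-2-enal
Product: 7 (E)-9-hydroxy-3,3,7-trimethylnon-7-enal, via Grignard reagent 5 (not isolated), via silyl enol ether 6 (not isolated)
Conditions: i-PrMgCl, THF, −10 °C; Mg, reflux; CuBr·SMe2 (5 mol %), Me3SiCl, DMPU, 4, −78 °C; 1 M HCl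
Reagents that add atoms: none
Why: The alkoxide-protected Grignard reagent undergoes copper-catalysed, chlorosilane-accelerated conjugate addition; trapping as the silyl enol ether suppresses 1,2-addition and the quaternary C4 is formed; acid work-up frees aldehyde and alcohol.

Step 3
Reactants: 7 (E)-9-hydroxy-3,3,7-trimethylnon-7-enal
Product: 8 (2E,9E)-11-hydroxy-5,5,9-trimethylundeca-2,9-dienal
Conditions: Ph3P=CHCHO, toluene, 80 °C
Reagents that add atoms: (triphenylphosphoranylidene)acetaldehyde O=CC=P(c1ccccc1)(c1ccccc1)c1ccccc1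
Why: Wittig reaction of a stabilised ylide with the saturated aldehyde should give the E enal; the free hydroxyl does not interfere.

Step 4
Reactants: 8 (2E,9E)-11-hydroxy-5,5,9-trimethylundeca-2,9-dienal
Product: 9 (2E,9E)-3,7,7-trimethyl-11-oxoundeca-2,9-dien-1-yl acetate
Conditions: Ac2O, pyridine, 4-(dimethylamino)pyridine (cat.), CH2Cl2, 0 °C
Reagents that add atoms: acetic anhydride CC(=O)OC(C)=O
Why: Acetylation masks the allylic alcohol with a group that can later be removed by hydride without acid, which the silyl dienol ether would not tolerate.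

Step 5
Reactants: 9 (2E,9E)-3,7,7-trimethyl-11-oxoundeca-2,9-dien-1-yl acetate
Product: 10 (2E,8E,10E)-11-(TBS-oxy)-3,7,7-trimethylundeca-2,8,10-trien-1-yl acetate
Conditions: TBSOTf, Et3N, Et2O, −78 → 0 °C
Reagents that add atoms: tert-butyldimethylsilyl trifluoromethanesulfonate CC(C)(C)[Si](C)(C)OS(=O)(=O)C(F)(F)F
Why: Soft enolisation (O-silylation, γ-deprotonation) of the s-trans enal should give the E enol ether; the new C=C next to the quaternary carbon is E for steric reasons; the acetate is not enolised.

Step 6
Reactants: 10 (2E,8E,10E)-11-(TBS-oxy)-3,7,7-trimethylundeca-2,8,10-trien-1-yl acetate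
Product: 11 (2E,8E,10E)-11-(TBS-oxy)-3,7,7-trimethylundeca-2,8,10-trien-1-ol
Conditions: i-Bu2AlH, CH2Cl2, −78 °C; aq. sodium potassium tartrate
Reagents that add atoms: none
Why: Reductive cleavage of the acetate under aprotic, non-acidic conditions leaves the silyl dienol ether intact.

Step 7
Reactants: 11 (2E,8E,10E)-11-(TBS-oxy)-3,7,7-trimethylundeca-2,8,10-trien-1-ol
Product: 12 (2E,8E,10E)-11-(TBS-oxy)-3,7,7-trimethylundeca-2,8,10-trienal
Conditions: MnO2, CH2Cl2, rt
Reagents that add atoms: none
Why: Neutral allylic oxidation with manganese dioxide gives the enal without E/Z isomerisation and without touching the dienol ether.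

Step 8
Reactants: 12 (2E,8E,10E)-11-(TBS-oxy)-3,7,7-trimethylundeca-2,8,10-trienal
Product: 13 8β-(TBS-oxy)-12-nordrim-6-en-11-al (5α-H, 9β-CHO, 10β-CH3)
Conditions: 3,3-diphenyl-1-(2-methylphenyl)tetrahydro-1H,3H-pyrrolo[1,2-c][1,3,2]oxazaborole·HNTf2 (20 mol %, enantiomer that gives the 10S adduct), CH2Cl2, −78 → −20 °C
Reagents that add atoms: none
Why: The oxazaborolidinium ion binds the formyl oxygen of the s-trans enal, lowers the LUMO of the trisubstituted dienophile and shields one face, so the electron-rich (E,E)-1-silyloxydiene adds in a concerted, asynchronous [4+2] in which C5–C10 (diene terminus to the β-carbon) runs ahead of C8–C9; the closest known reaction type is the cationic oxazaborolidine-catalysed enantioselective intramolecular Diels–Alder reaction of 2,7,9-decatrienals, here used with a β,β-disubstituted enal. Ring B is closed by the cycloaddition itself (both new σ-bonds lie in it) and ring A by the same C5–C10 bond through the four-carbon tether (fused mode, tether on the diene terminus). C10 is set by the catalyst, chosen to leave the (2Si,3Re) face of the enal open, and C5 follows from the anti tether in the endo transition state, which gives the trans fusion. C9 follows from the E enal (suprafacial addition keeps CHO cis to the C10 methyl) and C8 from the endo rule with the E enol ether (OTBS cis to CHO; this centre is erased later). The step needs endo/anti over exo/syn selectivity and clean face selection: Lewis acid activation strengthens the endo preference and the gem-dimethyl group on the tether favours the coiled, reactive conformer. Regiochemistry is fixed by the tether.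

Step 9
Reactants: 13 8β-(TBS-oxy)-12-nordrim-6-en-11-al
Product: 14 8β-(TBS-oxy)-12-nordriman-11-al
Conditions: H2 (1 atm), Pd/C, EtOAc, rt
Reagents that add atoms: none
Why: Catalytic hydrogenation of the cis-disubstituted ring alkene; it is done here because no hydrogenation is possible once the allyl ether or C8=C12 is present.

Step 10
Reactants: 15 4-bromo-2,5-dimethoxybenzaldehyde
Product: 16 4-bromo-2,5-dihydroxybenzaldehyde
Conditions: BBr3, CH2Cl2, −78 °C → rt; H2O
Reagents that add atoms: none
Why: Lewis acid cleavage of both aryl methyl ethers; it opens the way to placing different groups on the two oxygens.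

Step 11
Reactants: 16 4-bromo-2,5-dihydroxybenzaldehyde
Product: 17 5-(allyloxy)-4-bromo-2-hydroxybenzaldehyde
Conditions: allyl bromide (1.05 equiv), NaHCO3, KI (cat.), MeCN, 60 °C
Reagents that add atoms: allyl bromide C=CCBr
Why: Williamson alkylation; the 2-hydroxyl is held in a hydrogen bond to the formyl group, so the 5-hydroxyl (the later C6' oxygen) should react selectively.

Step 12
Reactants: 17 5-(allyloxy)-4-bromo-2-hydroxybenzaldehyde
Product: 18 5-(allyloxy)-4-bromo-2-methoxybenzaldehyde
Conditions: MeI, K2CO3, DMF, rt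
Reagents that add atoms: iodomethane CI
Why: O-methylation of the remaining phenol gives the later C3' methoxy group.

Step 13
Reactants: 18 5-(allyloxy)-4-bromo-2-methoxybenzaldehyde
Product: 19 [5-(allyloxy)-4-bromo-2-methoxyphenyl]methanol
Conditions: NaBH4, MeOH, 0 °C
Reagents that add atoms: none
Why: Borohydride reduction of the aldehyde to the C4' hydroxymethyl group.

Step 14
Reactants: 19 [5-(allyloxy)-4-bromo-2-methoxyphenyl]methanol
Product: 20 {[5-(allyloxy)-4-bromo-2-methoxybenzyl]oxy}(tert-butyl)diphenylsilane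
Conditions: TBDPSCl, imidazole, DMF, rt
Reagents that add atoms: tert-butyl(chloro)diphenylsilane CC(C)(C)[Si](Cl)(c1ccccc1)c1ccccc1
Why: Silylation; the TBDPS ether withstands aryllithium, acid and base and is removed only in step 22.

Step 15
Reactants: 14 8β-(TBS-oxy)-12-nordriman-11-al; 20 {[5-(allyloxy)-4-bromo-2-methoxybenzyl]oxy}(tert-butyl)diphenylsilane
Product: 22 (11RS)-11-[2-(allyloxy)-5-methoxy-4-(TBDPS-oxymethyl)phenyl]-8β-(TBS-oxy)-12-nordriman-11-ol, via aryllithium 21 (not isolated)
Conditions: t-BuLi (2 equiv), Et2O, −78 °C; 14, −78 °C; H2O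
Reagents that add atoms: none
Why: Bromine–lithium exchange and 1,2-addition to the hindered aldehyde form C11–C1'; both C11 epimers are acceptable because the oxygen is removed next; low temperature avoids carbolithiation of the allyl group and silyl migration.

Step 16
Reactants: 22 (11RS)-11-[2-(allyloxy)-5-methoxy-4-(TBDPS-oxymethyl)phenyl]-8β-(TBS-oxy)-12-nordriman-11-ol
Product: 24 11-[2-(allyloxy)-5-methoxy-4-(TBDPS-oxymethyl)phenyl]-12-nordriman-8β-ol, via silyl ether 23 (not isolated)
Conditions: Et3SiH, CF3CO2H, CH2Cl2, −20 → 0 °C; evaporate; TsOH·H2O (cat.), MeOH–CH2Cl2, rt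
Reagents that add atoms: none
Why: Ionic hydrogenation: the benzylic cation stabilised by the ortho alkoxy group is reduced by the silane; acid methanolysis then removes the secondary TBS ether while the primary TBDPS ether and the allyl ether stay.

Step 17
Reactants: 24 11-[2-(allyloxy)-5-methoxy-4-(TBDPS-oxymethyl)phenyl]-12-nordriman-8β-ol
Product: 25 11-[2-(allyloxy)-5-methoxy-4-(TBDPS-oxymethyl)phenyl]-12-nordriman-8-one
Conditions: Dess–Martin periodinane, CH2Cl2, rt
Reagents that add atoms: none
Why: Mild oxidation of the hindered axial alcohol; C9 is now next to a ketone and can settle in the equatorial (β-C11) arrangement.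

Step 18
Reactants: 25 11-[2-(allyloxy)-5-methoxy-4-(TBDPS-oxymethyl)phenyl]-12-nordriman-8-one
Product: 26 11-[2-(allyloxy)-5-methoxy-4-(TBDPS-oxymethyl)phenyl]drim-8(12)-ene
Conditions: Ph3PCH3Br, KN(SiMe3)2, THF–toluene, 0 → 60 °C
Reagents that add atoms: methyltriphenylphosphonium bromide C[P+](c1ccccc1)(c1ccccc1)c1ccccc1.[Br-]
Why: Wittig methylenation of the 8-ketone installs C12; any C9 epimer equilibrates under the basic conditions to the equatorial isomer, which is the one olefinated.

Step 19
Reactants: 26 11-[2-(allyloxy)-5-methoxy-4-(TBDPS-oxymethyl)phenyl]drim-8(12)-ene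
Product: 27 2-(drim-8(12)-en-11-yl)-4-methoxy-5-(TBDPS-oxymethyl)phenol
Conditions: Pd(PPh3)4 (5 mol %), K2CO3, MeOH, rt
Reagents that add atoms: none
Why: Zerovalent palladium ionises the aryl allyl ether and methoxide takes up the allyl group; this frees only the C6' oxygen without acid or hydrogen, so the exocyclic alkene is safe.

Step 20
Reactants: 27 2-(drim-8(12)-en-11-yl)-4-methoxy-5-(TBDPS-oxymethyl)phenol
Product: 28 2-(drim-8(12)-en-11-yl)-4,4-dimethoxy-5-(TBDPS-oxymethyl)cyclohexa-2,5-dien-1-one
Conditions: PhI(OAc)2, MeOH, 0 °C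
Reagents that add atoms: methanol CO
Why: Oxidative dearomatisation of a para-methoxyphenol: methanol adds to the phenoxonium ion at C3', so the ketone can only be at C6' and the ketal at C3'.

Step 21
Reactants: 28 2-(drim-8(12)-en-11-yl)-4,4-dimethoxy-5-(TBDPS-oxymethyl)cyclohexa-2,5-dien-1-one
Product: 29 (1S,6R)-1-(drim-8(12)-en-11-yl)-5,5-dimethoxy-4-(TBDPS-oxymethyl)-7-oxabicyclo[4.1.0]hept-3-en-2-one
Conditions: t-BuOOH, aq. NaOH, N-benzylcinchonidinium chloride (10 mol %), toluene, 0 °C
Reagents that add atoms: tert-butyl hydroperoxide CC(C)(C)OO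
Why: Weitz–Scheffer epoxidation: the peroxide anion adds to C2', the only unsubstituted β-carbon (C4' is blocked by its substituent and the ketal), and the enolate closes on oxygen; the chiral ammonium ion pair is to deliver oxygen to the face that gives the C1'/C2' configuration of 37, and the minor diastereomer should be separable because the decalin is enantiopure.

Step 22
Reactants: 29 (1S,6R)-1-(drim-8(12)-en-11-yl)-5,5-dimethoxy-4-(TBDPS-oxymethyl)-7-oxabicyclo[4.1.0]hept-3-en-2-one
Product: 30 (1S,6R)-1-(drim-8(12)-en-11-yl)-4-(hydroxymethyl)-7-oxabicyclo[4.1.0]hept-3-ene-2,5-dione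
Conditions: 48% aq. HF, MeCN, 0 °C → rt
Reagents that add atoms: water O
Why: Aqueous HF hydrolyses the deactivated ketal and cleaves the silyl ether in one operation; HF is too weak an acid to protonate the exocyclic alkene.

Step 23
Reactants: 30 (1S,6R)-1-(drim-8(12)-en-11-yl)-4-(hydroxymethyl)-7-oxabicyclo[4.1.0]hept-3-ene-2,5-dione
Product: 31 (1S,5S,6S)-1-(drim-8(12)-en-11-yl)-5-hydroxy-4-(hydroxymethyl)-7-oxabicyclo[4.1.0]hept-3-en-2-one
Conditions: Me4NBH(OAc)3, MeCN–AcOH, −30 °C
Reagents that add atoms: none
Why: Hydroxyl-directed triacetoxyborohydride reduction: boron bound to the CH2OH oxygen can reach only the neighbouring C3' carbonyl, not C6'; hydride should enter anti to the epoxide C–O bond (Felkin–Anh, away from the oxygen lone pairs), giving the cis epoxy alcohol.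

Step 24
Reactants: 31 (1S,5S,6S)-1-(drim-8(12)-en-11-yl)-5-hydroxy-4-(hydroxymethyl)-7-oxabicyclo[4.1.0]hept-3-en-2-one
Product: 32 (1S,5R,6S)-1-(drim-8(12)-en-11-yl)-5-(4-nitrobenzoyloxy)-4-[(4-nitrobenzoyloxy)methyl]-7-oxabicyclo[4.1.0]hept-3-en-2-one
Conditions: 4-nitrobenzoic acid, PPh3, diisopropyl azodicarboxylate (4 equiv each), toluene, 0 °C → rt
Reagents that add atoms: 4-nitrobenzoic acid OC(=O)c1ccc(cc1)[N+](=O)[O-]
Why: Double Mitsunobu esterification: the primary alcohol is esterified and the C3' alkoxyphosphonium ion is displaced with inversion, which sets the trans epoxy-alcohol relation; the electron-poor benzoate is a poor neighbouring group, so retention through participation is unlikely.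

Step 25
Reactants: 32 (1S,5R,6S)-1-(drim-8(12)-en-11-yl)-5-(4-nitrobenzoyloxy)-4-[(4-nitrobenzoyloxy)methyl]-7-oxabicyclo[4.1.0]hept-3-en-2-one
Product: 33 (1S,5R,6S)-1-(drim-8(12)-en-11-yl)-5-hydroxy-4-(hydroxymethyl)-7-oxabicyclo[4.1.0]hept-3-en-2-one
Conditions: K2CO3 (cat.), MeOH, 0 °C
Reagents that add atoms: none
Why: The activated nitrobenzoates undergo fast transesterification at low temperature, short enough to avoid epoxide migration in the trans epoxy alcohol.

Step 26
Reactants: 34 dimethyl 3-hydroxy-3-methylpentanedioate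
Product: 35 (S)-3-hydroxy-5-methoxy-3-methyl-5-oxopentanoic acid
Conditions: pig liver esterase, phosphate buffer pH 7.5, NaOH (pH-stat), rt; HCl
Reagents that add atoms: water O
Why: Enzymatic desymmetrisation of the prochiral diester: hydrolysis of one enantiotopic ester group creates the C3'' stereocentre.

Step 27
Reactants: 33 (1S,5R,6S)-1-(drim-8(12)-en-11-yl)-5-hydroxy-4-(hydroxymethyl)-7-oxabicyclo[4.1.0]hept-3-en-2-one; 35 (S)-3-hydroxy-5-methoxy-3-methyl-5-oxopentanoic acid
Product: 36 methyl (3R)-3-hydroxy-5-{[(1S,5R,6S)-1-(drim-8(12)-en-11-yl)-5-hydroxy-2-oxo-7-oxabicyclo[4.1.0]hept-3-en-4-yl]methoxy}-3-methyl-5-oxopentanoate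
Conditions: N-(3-dimethylaminopropyl)-N′-ethylcarbodiimide hydrochloride, 4-(dimethylamino)pyridine (cat.), CH2Cl2, 0 °C
Reagents that add atoms: none
Why: Carbodiimide esterification; the primary allylic hydroxyl should react well ahead of the hindered C3' hydroxyl and of the tertiary hydroxyl of 35; C3'' is untouched and becomes (R) only through the change in ranking of the arms.

Step 28
Reactants: 36 methyl (3R)-3-hydroxy-5-{[(1S,5R,6S)-1-(drim-8(12)-en-11-yl)-5-hydroxy-2-oxo-7-oxabicyclo[4.1.0]hept-3-en-4-yl]methoxy}-3-methyl-5-oxopentanoate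
Product: 37 (3R)-3-hydroxy-5-{[(1S,5R,6S)-1-(drim-8(12)-en-11-yl)-5-hydroxy-2-oxo-7-oxabicyclo[4.1.0]hept-3-en-4-yl]methoxy}-3-methyl-5-oxopentanoic acid (target)
Conditions: pig liver esterase, phosphate buffer pH 7.2, acetone (10%), rt
Reagents that add atoms: water O
Why: Esterase hydrolysis of a methyl ester at neutral pH, the usual way to free acids in base-sensitive substrates; the small methyl ester of this acyl unit is a natural substrate, while the ester of the bulky terpenoid alcohol should be cleaved much more slowly.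

Compound list

1 | 5-chloropent-1-yne | C#CCCCCl | starting material
2 | (E)-(5-chloro-2-methylpent-1-en-1-yl)dimethylalane | C[Al](C)/C=C(\C)CCCCl | intermediate
3 | (E)-6-chloro-3-methylhex-2-en-1-ol | OC/C=C(\C)CCCCl | intermediate
4 | 3-methylbut-2-enal | CC(C)=CC=O | starting material
5 | chloromagnesium (E)-6-(chloromagnesio)-3-methylhex-2-en-1-olate | Cl[Mg]CCC/C(C)=C/CO[Mg]Cl | intermediate
6 | trimethyl{[(7E)-3,3,7-trimethyl-9-(trimethylsilyloxy)nona-1,7-dien-1-yl]oxy}silane (enol ether geometry mixed) | C[Si](C)(C)OC=CC(C)(C)CCC/C(C)=C/CO[Si](C)(C)C | intermediate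
7 | (E)-9-hydroxy-3,3,7-trimethylnon-7-enal | O=CCC(C)(C)CCC/C(C)=C/CO | intermediate
8 | (2E,9E)-11-hydroxy-5,5,9-trimethylundeca-2,9-dienal | O=C/C=C/CC(C)(C)CCC/C(C)=C/CO | intermediate
9 | (2E,9E)-3,7,7-trimethyl-11-oxoundeca-2,9-dien-1-yl acetate | CC(=O)OC/C=C(\C)CCCC(C)(C)C/C=C/C=O | intermediate
10 | (2E,8E,10E)-11-[(tert-butyldimethylsilyl)oxy]-3,7,7-trimethylundeca-2,8,10-trien-1-yl acetate | CC(=O)OC/C=C(\C)CCCC(C)(C)/C=C/C=C/O[Si](C)(C)C(C)(C)C | intermediate
11 | (2E,8E,10E)-11-[(tert-butyldimethylsilyl)oxy]-3,7,7-trimethylundeca-2,8,10-trien-1-ol | OC/C=C(\C)CCCC(C)(C)/C=C/C=C/O[Si](C)(C)C(C)(C)C | intermediate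
12 | (2E,8E,10E)-11-[(tert-butyldimethylsilyl)oxy]-3,7,7-trimethylundeca-2,8,10-trienal | O=C/C=C(\C)CCCC(C)(C)/C=C/C=C/O[Si](C)(C)C(C)(C)C | intermediate
13 | 8β-[(tert-butyldimethylsilyl)oxy]-12-nordrim-6-en-11-al | [C@H]1(O[Si](C)(C)C(C)(C)C)C=C[C@H]2C(C)(C)CCC[C@]2(C)[C@H]1C=O | intermediate
14 | 8β-[(tert-butyldimethylsilyl)oxy]-12-nordriman-11-al | [C@H]1(O[Si](C)(C)C(C)(C)C)CC[C@H]2C(C)(C)CCC[C@]2(C)[C@H]1C=O | intermediate
15 | 4-bromo-2,5-dimethoxybenzaldehyde | COc1cc(C=O)c(OC)cc1Br | starting material
16 | 4-bromo-2,5-dihydroxybenzaldehyde | Oc1cc(C=O)c(O)cc1Br | intermediate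
17 | 5-(allyloxy)-4-bromo-2-hydroxybenzaldehyde | C=CCOc1cc(C=O)c(O)cc1Br | intermediate
18 | 5-(allyloxy)-4-bromo-2-methoxybenzaldehyde | C=CCOc1cc(C=O)c(OC)cc1Br | intermediate
19 | [5-(allyloxy)-4-bromo-2-methoxyphenyl]methanol | C=CCOc1cc(CO)c(OC)cc1Br | intermediate
20 | {[5-(allyloxy)-4-bromo-2-methoxybenzyl]oxy}(tert-butyl)diphenylsilane | C=CCOc1cc(CO[Si](c2ccccc2)(c2ccccc2)C(C)(C)C)c(OC)cc1Br | intermediate
21 | [2-(allyloxy)-5-methoxy-4-(TBDPS-oxymethyl)phenyl]lithium | [Li]c1cc(OC)c(CO[Si](c2ccccc2)(c2ccccc2)C(C)(C)C)cc1OCC=C | intermediate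
22 | (11RS)-11-[2-(allyloxy)-5-methoxy-4-(TBDPS-oxymethyl)phenyl]-8β-(TBS-oxy)-12-nordriman-11-ol | [C@H]1(O[Si](C)(C)C(C)(C)C)CC[C@H]2C(C)(C)CCC[C@]2(C)[C@H]1C(O)c1cc(OC)c(CO[Si](c2ccccc2)(c2ccccc2)C(C)(C)C)cc1OCC=C | intermediate
23 | 11-[2-(allyloxy)-5-methoxy-4-(TBDPS-oxymethyl)phenyl]-8β-(TBS-oxy)-12-nordrimane | [C@H]1(O[Si](C)(C)C(C)(C)C)CC[C@H]2C(C)(C)CCC[C@]2(C)[C@H]1Cc1cc(OC)c(CO[Si](c2ccccc2)(c2ccccc2)C(C)(C)C)cc1OCC=C | intermediate
24 | 11-[2-(allyloxy)-5-methoxy-4-(TBDPS-oxymethyl)phenyl]-12-nordriman-8β-ol | [C@H]1(O)CC[C@H]2C(C)(C)CCC[C@]2(C)[C@H]1Cc1cc(OC)c(CO[Si](c2ccccc2)(c2ccccc2)C(C)(C)C)cc1OCC=C | intermediate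
25 | 11-[2-(allyloxy)-5-methoxy-4-(TBDPS-oxymethyl)phenyl]-12-nordriman-8-one | O=C1CC[C@H]2C(C)(C)CCC[C@]2(C)[C@H]1Cc1cc(OC)c(CO[Si](c2ccccc2)(c2ccccc2)C(C)(C)C)cc1OCC=C | intermediate
26 | 11-[2-(allyloxy)-5-methoxy-4-(TBDPS-oxymethyl)phenyl]drim-8(12)-ene | C=C1CC[C@H]2C(C)(C)CCC[C@]2(C)[C@H]1Cc1cc(OC)c(CO[Si](c2ccccc2)(c2ccccc2)C(C)(C)C)cc1OCC=C | intermediate
27 | 2-(drim-8(12)-en-11-yl)-4-methoxy-5-(TBDPS-oxymethyl)phenol | C=C1CC[C@H]2C(C)(C)CCC[C@]2(C)[C@H]1Cc1cc(OC)c(CO[Si](c2ccccc2)(c2ccccc2)C(C)(C)C)cc1O | intermediate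
28 | 2-(drim-8(12)-en-11-yl)-4,4-dimethoxy-5-(TBDPS-oxymethyl)cyclohexa-2,5-dien-1-one | C=C1CC[C@H]2C(C)(C)CCC[C@]2(C)[C@H]1CC1=CC(OC)(OC)C(CO[Si](c2ccccc2)(c2ccccc2)C(C)(C)C)=CC1=O | intermediate
29 | (1S,6R)-1-(drim-8(12)-en-11-yl)-5,5-dimethoxy-4-(TBDPS-oxymethyl)-7-oxabicyclo[4.1.0]hept-3-en-2-one | C=C1CC[C@H]2C(C)(C)CCC[C@]2(C)[C@H]1C[C@]12O[C@H]1C(OC)(OC)C(CO[Si](c3ccccc3)(c3ccccc3)C(C)(C)C)=CC2=O | intermediate
30 | (1S,6R)-1-(drim-8(12)-en-11-yl)-4-(hydroxymethyl)-7-oxabicyclo[4.1.0]hept-3-ene-2,5-dione | C=C1CC[C@H]2C(C)(C)CCC[C@]2(C)[C@H]1C[C@]12O[C@H]1C(=O)C(CO)=CC2=O | intermediate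
31 | (1S,5S,6S)-1-(drim-8(12)-en-11-yl)-5-hydroxy-4-(hydroxymethyl)-7-oxabicyclo[4.1.0]hept-3-en-2-one (cis epoxy alcohol) | C=C1CC[C@H]2C(C)(C)CCC[C@]2(C)[C@H]1C[C@]12O[C@H]1[C@@H](O)C(CO)=CC2=O | intermediate
32 | (1S,5R,6S)-1-(drim-8(12)-en-11-yl)-5-(4-nitrobenzoyloxy)-4-[(4-nitrobenzoyloxy)methyl]-7-oxabicyclo[4.1.0]hept-3-en-2-one | C=C1CC[C@H]2C(C)(C)CCC[C@]2(C)[C@H]1C[C@]12O[C@H]1[C@H](OC(=O)c3ccc(cc3)[N+](=O)[O-])C(COC(=O)c3ccc(cc3)[N+](=O)[O-])=CC2=O | intermediate
33 | (1S,5R,6S)-1-(drim-8(12)-en-11-yl)-5-hydroxy-4-(hydroxymethyl)-7-oxabicyclo[4.1.0]hept-3-en-2-one (trans epoxy alcohol) | C=C1CC[C@H]2C(C)(C)CCC[C@]2(C)[C@H]1C[C@]12O[C@H]1[C@H](O)C(CO)=CC2=O | intermediate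
34 | dimethyl 3-hydroxy-3-methylpentanedioate | COC(=O)CC(C)(O)CC(=O)OC | starting material
35 | (S)-3-hydroxy-5-methoxy-3-methyl-5-oxopentanoic acid | OC(=O)C[C@](C)(O)CC(=O)OC | intermediate
36 | methyl (3R)-3-hydroxy-5-{[(1S,5R,6S)-1-(drim-8(12)-en-11-yl)-5-hydroxy-2-oxo-7-oxabicyclo[4.1.0]hept-3-en-4-yl]methoxy}-3-methyl-5-oxopentanoate | C=C1CC[C@H]2C(C)(C)CCC[C@]2(C)[C@H]1C[C@]12O[C@H]1[C@H](O)C(COC(=O)C[C@](C)(O)CC(=O)OC)=CC2=O | intermediate
37 | (3R)-3-hydroxy-5-{[(1S,5R,6S)-1-(drim-8(12)-en-11-yl)-5-hydroxy-2-oxo-7-oxabicyclo[4.1.0]hept-3-en-4-yl]methoxy}-3-methyl-5-oxopentanoic acid | C=C1CC[C@H]2C(C)(C)CCC[C@]2(C)[C@H]1C[C@]12O[C@H]1[C@H](O)C(COC(=O)C[C@](C)(O)CC(=O)O)=CC2=O | target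

Total step count: 28. Longest linear sequence: 22 steps (steps 1–9, 15–25, 27 and 28).

Least certain steps

Step 8 (key step). Three processes may spoil it. Silyl transfer from the dienol ether to the triflimide counter-ion would release an achiral silyl Lewis acid and erode face selection. Bond formation at the quaternary C10 may be slow, with leakage through the exo (cis-fused) transition state as the C4 and C10 methyl groups become 1,3-diaxial. The sense of induction for a β,β-disubstituted enal is not secured by close analogy; the catalyst is available in both mirror-image forms. Fallback with auxiliary control, from 12 back to 13: 12 is acetalised with anti-2,4-bis(trimethylsilyloxy)pentane (one enantiomer, of the sense that leads to 13) and catalytic Me3SiOTf at −78 °C to the trans-4,6-dimethyl-1,3-dioxane acetal F1. More Me3SiOTf ionises F1 to a vinyl oxocarbenium ion that undergoes the ionic intramolecular Diels–Alder reaction under control of the C2-symmetric diol and recloses to the 11,11-(anti-pentane-2,4-diyldioxy) cycloadduct F2. Pyridinium tosylate in wet acetone then gives 13.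

Step 2. Formation of the dimagnesium reagent may be incomplete, and 1,2-addition to the enal may compete. Fallback, from 3 (through 5) back to 7: the Grignard reagent is added with catalytic CuI to diethyl isopropylidenemalonate, an acceptor that cannot undergo 1,2-addition, to give diethyl 2-[(6E)-8-hydroxy-2,6-dimethyloct-6-en-2-yl]propanedioate F3. Dealkoxycarbonylation (LiCl, wet DMSO, 150 °C) gives ethyl (7E)-9-hydroxy-3,3,7-trimethylnon-7-enoate F4, and i-Bu2AlH at −78 °C gives 7.

Step 21. Face selection may be poor if the ion-pair catalyst and the bias of the chiral side chain are mismatched. Fallback with a covalent auxiliary, from 28 back to 30: 28 is transketalised with (2S,4S)-pentane-2,4-diol (pyridinium tosylate, benzene) to the spiro 1,3-dioxane dienone F5. Epoxidation with t-BuOOH and DBU, directed by the axial methyl group of the dioxane, gives the epoxy ketal F6, and 48% aq. HF in MeCN gives 30.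

Step 23. The wrong carbonyl may be reduced, conjugate reduction may occur, or hydride may enter on both faces. Fallback with catalyst control, from 30 back to 33 (steps 24 and 25 are then not needed): 30 is silylated (Et3SiCl, imidazole) to the triethylsilyl ether F7. Reduction with catecholborane and the B-methyl oxazaborolidine from diphenylprolinol, in the antipode that delivers hydride on the epoxide face, addresses the less hindered C3' carbonyl and gives the trans carbinol F8. HF·pyridine then gives 33.

Step 28. The enzyme may also cleave the allylic ester, or conversion may be low because of poor solubility. Fallback without a protecting group, from 33 directly to 37: 33 is acylated at the primary hydroxyl with 3-hydroxy-3-methylglutaric anhydride (pyridine, catalytic 4-(dimethylamino)pyridine). This gives 37 together with its C3'' epimer F9, and the two are separated by preparative HPLC. This fallback also removes the dependence on the enantiomeric purity of 35.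

## Further compounds

F1 | step 8 | 2-[(1E,7E,9E)-10-(TBS-oxy)-2,6,6-trimethyldeca-1,7,9-trien-1-yl]-trans-4,6-dimethyl-1,3-dioxane (one enantiomer; auxiliary stereochemistry not shown here or in F2) | CC1CC(C)OC(/C=C(\C)CCCC(C)(C)/C=C/C=C/O[Si](C)(C)C(C)(C)C)O1
F2 | step 8 | 11,11-(anti-pentane-2,4-diyldioxy)-8β-(TBS-oxy)-12-nordrim-6-ene | [C@H]1(O[Si](C)(C)C(C)(C)C)C=C[C@H]2C(C)(C)CCC[C@]2(C)[C@H]1C1OC(C)CC(C)O1
F3 | step 2 | diethyl 2-[(6E)-8-hydroxy-2,6-dimethyloct-6-en-2-yl]propanedioate | CCOC(=O)C(C(=O)OCC)C(C)(C)CCC/C(C)=C/CO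
F4 | step 2 | ethyl (7E)-9-hydroxy-3,3,7-trimethylnon-7-enoate | CCOC(=O)CC(C)(C)CCC/C(C)=C/CO
F5 | step 21 | (2S,4S)-pentane-2,4-diyl ketal analogue of 28 (spiro 1,3-dioxane dienone) | C=C1CC[C@H]2C(C)(C)CCC[C@]2(C)[C@H]1CC1=CC2(O[C@@H](C)C[C@H](C)O2)C(CO[Si](c3ccccc3)(c3ccccc3)C(C)(C)C)=CC1=O
F6 | step 21 | (2S,4S)-pentane-2,4-diyl ketal analogue of 29 (epoxy ketal) | C=C1CC[C@H]2C(C)(C)CCC[C@]2(C)[C@H]1C[C@]12O[C@H]1C1(O[C@@H](C)C[C@H](C)O1)C(CO[Si](c3ccccc3)(c3ccccc3)C(C)(C)C)=CC2=O
F7 | step 23 | triethylsilyl ether of 30 | C=C1CC[C@H]2C(C)(C)CCC[C@]2(C)[C@H]1C[C@]12O[C@H]1C(=O)C(CO[Si](CC)(CC)CC)=CC2=O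
F8 | step 23 | primary triethylsilyl ether of 33 | C=C1CC[C@H]2C(C)(C)CCC[C@]2(C)[C@H]1C[C@]12O[C@H]1[C@H](O)C(CO[Si](CC)(CC)CC)=CC2=O
F9 | step 28 | C3'' epimer of 37 (3S) | C=C1CC[C@H]2C(C)(C)CCC[C@]2(C)[C@H]1C[C@]12O[C@H]1[C@H](O)C(COC(=O)C[C@@](C)(O)CC(=O)O)=CC2=O
A1 | alternative 1 | open-chain (Z)-β-iodoenone epoxy aldehyde (C3' aldehyde, C4' iodide, 4-methoxybenzyl ether) | C=C1CC[C@H]2C(C)(C)CCC[C@]2(C)[C@H]1C[C@@]1(O[C@H]1C=O)C(=O)/C=C(\I)COCc1ccc(OC)cc1
A2 | alternative 1 | epoxyquinol 4-methoxybenzyl ether | C=C1CC[C@H]2C(C)(C)CCC[C@]2(C)[C@H]1C[C@]12O[C@H]1[C@H](O)C(COCc3ccc(OC)cc3)=CC2=O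
A3 | alternative 2 | 11-[2,5-dimethoxy-4-(TBS-oxymethyl)phenyl]drim-8(12)-ene | C=C1CC[C@H]2C(C)(C)CCC[C@]2(C)[C@H]1Cc1cc(OC)c(CO[Si](C)(C)C(C)(C)C)cc1OC
A4 | alternative 2 | quinone bisketal | C=C1CC[C@H]2C(C)(C)CCC[C@]2(C)[C@H]1CC1=CC(OC)(OC)C(CO[Si](C)(C)C(C)(C)C)=CC1(OC)OC
A5 | alternative 2 | monoketal with the C3' ketone and the C6' ketal | C=C1CC[C@H]2C(C)(C)CCC[C@]2(C)[C@H]1CC1=CC(=O)C(CO[Si](C)(C)C(C)(C)C)=CC1(OC)OC
A6 | alternative 2 | monoketal with the C6' ketone and the C3' ketal | C=C1CC[C@H]2C(C)(C)CCC[C@]2(C)[C@H]1CC1=CC(OC)(OC)C(CO[Si](C)(C)C(C)(C)C)=CC1=O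
A7 | alternative 3 | (S)-10,11-epoxyfarnesyl 2,5-dimethoxy-4-(TBS-oxymethyl)benzene | CC1(C)O[C@H]1CC/C(C)=C/CC/C(C)=C/Cc1cc(OC)c(CO[Si](C)(C)C(C)(C)C)cc1OC
A8 | alternative 3 | 3β-hydroxyalbicanyl dimethoxyarene | C=C1CC[C@H]2C(C)(C)[C@@H](O)CC[C@]2(C)[C@H]1Cc1cc(OC)c(CO[Si](C)(C)C(C)(C)C)cc1OC
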